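The ten-membered ring is closed last at the C5–C6 bond (cyclodeca[b]furan numbering: C5 is the ring CH2 beside the glycolate-bearing C4, C6 the alkene carbon carrying CH2OAc) by a nickel-catalysed reductive coupling of a primary alkyl iodide with a (Z)-alkenyl bromide. One operation forges this C(sp3)–C(sp2) bond, closes the carbocycle and transfers the bromide geometry to the endocyclic alkene. The step exploits the cis-fused γ-lactone (C3a/C11a), which holds both arms on one face. The precursor is this α-methylene lactone carrying a 2-bromoallyl acetate arm and a CH2I next to the acylated C4 carbinol, assembled from (S)-citronellal and (S)-glyceraldehyde acetonide by an indium Barbier lactone annulation.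

Key step: step 13

Assumption: in step 9 the allylindium is taken to react through the internally coordinated chair arrangement described there; the fallback given for step 9 covers the opposite facial sense. (S)-Glyceraldehyde acetonide is taken as purchased and distilled before use.

Step 1
Reactants: 1 (S)-citronellal
Product: 2 (6S)-8,8-dimethoxy-2,6-dimethyloct-2-ene
Conditions: CH(OMe)3, MeOH, PPTS (cat.), rt
Reagents that add atoms: trimethyl orthoformate, COC(OC)OC; methanol, CO
Why: Acid-catalysed acetalisation masks the aldehyde for the next five steps; the mild pyridinium catalyst avoids the carbonyl-ene cyclisation of citronellal, and the methyl-bearing stereocentre, which becomes C10 of the target, is not touched.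

Step 2
Reactants: 2 (6S)-8,8-dimethoxy-2,6-dimethyloct-2-ene
Product: 4 (4S)-6,6-dimethoxy-4-methylhexanal, via secondary ozonide 3 (not isolated)
Conditions: O3, CH2Cl2, −78 °C; then PPh3, −78 °C to rt
Reagents that add atoms: ozone, [O-][O+]=O
Why: Ozonolysis with reductive work-up: the electron-rich trisubstituted alkene adds ozone, the ozonide is reduced by the phosphine to the aldehyde and acetone, and the acetal survives.

Step 3
Reactants: 4 (4S)-6,6-dimethoxy-4-methylhexanal; 5 ethyl (triphenylphosphoranylidene)acetate
Product: 7 ethyl (2Z,6S)-2-bromo-8,8-dimethoxy-6-methyloct-2-enoate, via bromo ylide 6 (not isolated)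
Conditions: 5, NBS, CH2Cl2, −20 °C, 30 min; then 4, −20 °C to rt
Reagents that add atoms: N-bromosuccinimide, O=C1CCC(=O)N1Br
Why: One-pot halogenation–Wittig olefination: the stabilised ylide is brominated at carbon and the bromo ylide olefinates the aldehyde with the ester trans to the chain, so that bromine and chain are cis (Z), the geometry that later becomes the cis ring alkene; the minor E isomer should be removable by chromatography.

Step 4
Reactants: 7 ethyl (2Z,6S)-2-bromo-8,8-dimethoxy-6-methyloct-2-enoate
Product: 8 (2Z,6S)-2-bromo-8,8-dimethoxy-6-methyloct-2-en-1-ol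
Conditions: i-Bu2AlH (2.2 equiv), CH2Cl2, −78 °C; aq. potassium sodium tartrate work-up
Reagents that add atoms: none
Why: 1,2-Reduction of the α-bromo enoate by the aluminium hydride at low temperature gives the allylic alcohol and leaves the alkenyl bromide, the alkene geometry and the acetal unchanged.

Step 5
Reactants: 8 (2Z,6S)-2-bromo-8,8-dimethoxy-6-methyloct-2-en-1-ol
Product: 9 (2Z,6S)-2-bromo-8,8-dimethoxy-6-methyloct-2-en-1-yl acetate
Conditions: Ac2O, pyridine, DMAP (cat.), CH2Cl2, 0 °C to rt
Reagents that add atoms: acetic anhydride, CC(=O)OC(C)=O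
Why: Nucleophile-catalysed acetylation of the primary allylic alcohol installs the acetate of the target, which also serves as protecting group to the end.

Step 6
Reactants: 9 (2Z,6S)-2-bromo-8,8-dimethoxy-6-methyloct-2-en-1-yl acetate
Product: 10 (2Z,6S)-2-bromo-6-methyl-8-oxooct-2-en-1-yl acetate
Conditions: 1 M aq. HCl, THF, rt
Reagents that add atoms: water, O
Why: Acid-catalysed hydrolysis of the dimethyl acetal frees the aldehyde under conditions mild enough for the allylic acetate and the alkenyl bromide.

Step 7
Reactants: 11 (S)-2,2-dimethyl-1,3-dioxolane-4-carbaldehyde; 12 methyl acrylate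
Product: 13 methyl 2-{[(4S)-2,2-dimethyl-1,3-dioxolan-4-yl](hydroxy)methyl}prop-2-enoate (both carbinol epimers)
Conditions: DABCO (0.5 equiv), excess 12, 1,4-dioxane/H2O (1:1), rt, several days
Reagents that add atoms: none
Why: Morita–Baylis–Hillman reaction: the amine adds to the acrylate, the resulting enolate adds to the aldehyde and the amine is eliminated; the new carbinol centre forms as a mixture, which does not matter because it becomes sp2 in step 8, and the dioxolane centre should be kept because the aldehyde is consumed without enolisation.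

Step 8
Reactants: 13 methyl 2-{[(4S)-2,2-dimethyl-1,3-dioxolan-4-yl](hydroxy)methyl}prop-2-enoate
Product: 14 methyl (2Z)-2-(bromomethyl)-3-[(4R)-2,2-dimethyl-1,3-dioxolan-4-yl]prop-2-enoate (same spatial arrangement at the dioxolane carbon; the descriptor changes by priority only)
Conditions: NBS, Me2S, CH2Cl2, 0 °C; then 13, 0 °C to rt
Reagents that add atoms: N-bromosuccinimide, O=C1CCC(=O)N1Br
Why: Corey–Kim-type bromination with allylic transposition (SN2′): the alkoxysulfonium group departs as bromide attacks the CH2 terminus, giving the conjugated, thermodynamically preferred Z bromide (ester trans to the dioxolane) under neutral conditions that spare the acetonide.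

Step 9
Reactants: 10 (2Z,6S)-2-bromo-6-methyl-8-oxooct-2-en-1-yl acetate; 14 methyl (2Z)-2-(bromomethyl)-3-[(4R)-2,2-dimethyl-1,3-dioxolan-4-yl]prop-2-enoate
Product: 16 (2Z,6S)-2-bromo-7-[(2S,3S)-3-[(4R)-2,2-dimethyl-1,3-dioxolan-4-yl]-4-methylidene-5-oxooxolan-2-yl]-6-methylhept-2-en-1-yl acetate (cis-lactone), via syn hydroxy ester 15 (not isolated)
Conditions: In powder (1.5 equiv), THF/H2O (1:1), rt; then PPTS (cat.), toluene, 60 °C
Reagents that add atoms: none
Why: Barbier allylation and lactonisation: indium inserts into the allylic C–Br bond and the (Z)-allylindium adds through its γ-carbon in a chair transition state with the dioxolanyl group axial, which should give the syn hydroxy ester and after acid-catalysed loss of methanol the cis-lactone, while the dioxolane stereocentre, whose C–O bond is held in the alkene plane by coordination to indium, directs the aldehyde to the face opposite the dioxolane CH2 and thereby sets both new centres (S at the lactone carbinol C11a, S at C3a).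

Step 10
Reactants: 16 cis-lactone acetonide
Product: 17 (2Z,6S)-2-bromo-7-[(2S,3R)-3-[(1R)-1,2-dihydroxyethyl]-4-methylidene-5-oxooxolan-2-yl]-6-methylhept-2-en-1-yl acetate
Conditions: AcOH/H2O (4:1), 40 °C
Reagents that add atoms: none
Why: Acid-catalysed hydrolysis of the acetonide frees the 1,2-diol; dilute acetic acid should be too mild to open the lactone or to move it to the neighbouring hydroxyl, and the acetate and alkenyl bromide are stable.

Step 11
Reactants: 17 lactone diol
Product: 18 (2Z,6S)-2-bromo-7-[(2S,3R)-3-[(1R)-1-hydroxy-2-iodoethyl]-4-methylidene-5-oxooxolan-2-yl]-6-methylhept-2-en-1-yl acetate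
Conditions: PPh3, I2, imidazole, CH2Cl2, 0 °C (reagent premixed, then 17)
Reagents that add atoms: iodine, II
Why: Appel-type iodination with the preformed phosphonium iodide is selective for the unhindered primary hydroxyl at low temperature, so the secondary carbinol centre keeps its hydroxyl and configuration.

Step 12
Reactants: 18 iodohydrin; 19 {[tert-butyl(dimethyl)silyl]oxy}acetic acid
Product: 20 (2Z,6S)-2-bromo-7-[(2S,3S)-3-[(1R)-1-({[tert-butyl(dimethyl)silyl]oxy}acetoxy)-2-iodoethyl]-4-methylidene-5-oxooxolan-2-yl]-6-methylhept-2-en-1-yl acetate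
Conditions: DIC, DMAP (cat.), CH2Cl2, 0 °C to rt
Reagents that add atoms: none
Why: Steglich esterification acylates the remaining secondary hydroxyl with retention (its C–O bond is not broken) and brings in the glycolate in silyl-protected form; the neighbouring iodide should not close to an epoxide under these weakly basic conditions.

Step 13
Reactants: 20 bromo iodo lactone
Product: 21 [(3aS,4S,6E,10S,11aS)-4-({[tert-butyl(dimethyl)silyl]oxy}acetoxy)-10-methyl-3-methylidene-2-oxo-2,3,3a,4,5,8,9,10,11,11a-decahydrocyclodeca[b]furan-6-yl]methyl acetate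
Conditions: NiBr2·DME (30 mol %), 4,4′-di-tert-butyl-2,2′-bipyridine (35 mol %), Mn powder (4 equiv), NaI (25 mol %), DMA, 35 °C, 20 added by syringe pump over 10 h (final 2 mM)
Reagents that add atoms: none
Why: Zerovalent nickel, formed from NiBr2·DME, the bipyridine and Mn, inserts into the alkenyl C–Br bond with retention of geometry, low-valent nickel abstracts the iodine atom of the primary iodide, and the alkyl radical is captured at the alkenylnickel centre of the same molecule, after which reductive elimination forms the C5–C6 bond. The closest known reaction type is the nickel-catalysed reductive cross-electrophile coupling of alkenyl bromides with primary alkyl iodides, established for intermolecular and for smaller ring-forming cases and used here as a macrocyclisation. The ten-membered carbocycle closes by intramolecular C(sp3)–C(sp2) bond formation with both alkene carbons inside the new ring, so the (Z)-bromide becomes the endocyclic trisubstituted alkene with the two ring bonds cis. No stereocentre is created and the four existing ones are not epimerisable under the neutral conditions. The step needs cross- over homo-coupling, ring closure over oligomerisation and tolerance of the allylic acetate, the β-acyloxy iodide and the methylene lactone. The two different activation modes of the halides, slow addition at high dilution, the cis-lactone that points both arms to one face, and Mn in place of Zn (no direct metal insertion into the C–I bond and hence no β-acyloxy elimination) should secure this.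

Step 14
Reactants: 21 silyl-protected macrocycle
Product: 22 [(3aS,4S,6E,10S,11aS)-4-(hydroxyacetoxy)-10-methyl-3-methylidene-2-oxo-2,3,3a,4,5,8,9,10,11,11a-decahydrocyclodeca[b]furan-6-yl]methyl acetate (CNP0156635.1)
Conditions: HF·pyridine, THF/pyridine, 0 °C to rt
Reagents that add atoms: none
Why: Fluoride-mediated cleavage of the primary silyl ether under buffered conditions frees the glycolate hydroxyl without hydrolysing or migrating the three esters and without adding to the methylene lactone.

Compound list
1 | (S)-citronellal | CC(C)=CCC[C@H](C)CC=O | starting material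
2 | (6S)-8,8-dimethoxy-2,6-dimethyloct-2-ene | CC(C)=CCC[C@H](C)CC(OC)OC | intermediate
3 | 3-[(3S)-5,5-dimethoxy-3-methylpentyl]-5,5-dimethyl-1,2,4-trioxolane (secondary ozonide, not isolated) | CC1(C)OOC(CC[C@H](C)CC(OC)OC)O1 | intermediate
4 | (4S)-6,6-dimethoxy-4-methylhexanal | O=CCC[C@H](C)CC(OC)OC | intermediate
5 | ethyl (triphenylphosphoranylidene)acetate | CCOC(=O)C=P(c1ccccc1)(c1ccccc1)c1ccccc1 | starting material
6 | ethyl bromo(triphenylphosphoranylidene)acetate (bromo ylide, not isolated) | CCOC(=O)C(Br)=P(c1ccccc1)(c1ccccc1)c1ccccc1 | intermediate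
7 | ethyl (2Z,6S)-2-bromo-8,8-dimethoxy-6-methyloct-2-enoate | CCOC(=O)/C(Br)=C/CC[C@H](C)CC(OC)OC | intermediate
8 | (2Z,6S)-2-bromo-8,8-dimethoxy-6-methyloct-2-en-1-ol | OC/C(Br)=C/CC[C@H](C)CC(OC)OC | intermediate
9 | (2Z,6S)-2-bromo-8,8-dimethoxy-6-methyloct-2-en-1-yl acetate | CC(=O)OC/C(Br)=C/CC[C@H](C)CC(OC)OC | intermediate
10 | (2Z,6S)-2-bromo-6-methyl-8-oxooct-2-en-1-yl acetate | CC(=O)OC/C(Br)=C/CC[C@H](C)CC=O | intermediate
11 | (S)-2,2-dimethyl-1,3-dioxolane-4-carbaldehyde ((S)-glyceraldehyde acetonide) | O=C[C@@H]1COC(C)(C)O1 | starting material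
12 | methyl acrylate | C=CC(=O)OC | starting material
13 | methyl 2-{[(4S)-2,2-dimethyl-1,3-dioxolan-4-yl](hydroxy)methyl}prop-2-enoate (both carbinol epimers) | C=C(C(=O)OC)C(O)[C@@H]1COC(C)(C)O1 | intermediate
14 | methyl (2Z)-2-(bromomethyl)-3-[(4R)-2,2-dimethyl-1,3-dioxolan-4-yl]prop-2-enoate | BrC/C(C(=O)OC)=C\[C@@H]1COC(C)(C)O1 | intermediate
15 | methyl (3S,4S,6S,9Z)-11-acetoxy-10-bromo-3-[(4R)-2,2-dimethyl-1,3-dioxolan-4-yl]-4-hydroxy-6-methyl-2-methylideneundec-9-enoate (syn hydroxy ester, not isolated) | C=C(C(=O)OC)[C@H]([C@@H]1COC(C)(C)O1)[C@@H](O)C[C@@H](C)CC/C=C(/COC(C)=O)Br | intermediate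
16 | (2Z,6S)-2-bromo-7-[(2S,3S)-3-[(4R)-2,2-dimethyl-1,3-dioxolan-4-yl]-4-methylidene-5-oxooxolan-2-yl]-6-methylhept-2-en-1-yl acetate | C=C1C(=O)O[C@@H](C[C@@H](C)CC/C=C(/COC(C)=O)Br)[C@H]1[C@@H]2COC(C)(C)O2 | intermediate
17 | (2Z,6S)-2-bromo-7-[(2S,3R)-3-[(1R)-1,2-dihydroxyethyl]-4-methylidene-5-oxooxolan-2-yl]-6-methylhept-2-en-1-yl acetate | C=C1C(=O)O[C@@H](C[C@@H](C)CC/C=C(/COC(C)=O)Br)[C@H]1[C@H](CO)O | intermediate
18 | (2Z,6S)-2-bromo-7-[(2S,3R)-3-[(1R)-1-hydroxy-2-iodoethyl]-4-methylidene-5-oxooxolan-2-yl]-6-methylhept-2-en-1-yl acetate | C=C1C(=O)O[C@@H](C[C@@H](C)CC/C=C(/COC(C)=O)Br)[C@H]1[C@H](CI)O | intermediate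
19 | {[tert-butyl(dimethyl)silyl]oxy}acetic acid | CC(C)(C)[Si](C)(C)OCC(=O)O | starting material
20 | (2Z,6S)-2-bromo-7-[(2S,3S)-3-[(1R)-1-({[tert-butyl(dimethyl)silyl]oxy}acetoxy)-2-iodoethyl]-4-methylidene-5-oxooxolan-2-yl]-6-methylhept-2-en-1-yl acetate | C=C1C(=O)O[C@@H](C[C@@H](C)CC/C=C(/COC(C)=O)Br)[C@H]1[C@H](CI)OC(=O)CO[Si](C)(C)C(C)(C)C | intermediate
21 | [(3aS,4S,6E,10S,11aS)-4-({[tert-butyl(dimethyl)silyl]oxy}acetoxy)-10-methyl-3-methylidene-2-oxo-2,3,3a,4,5,8,9,10,11,11a-decahydrocyclodeca[b]furan-6-yl]methyl acetate | C=C1C(=O)O[C@H]2C[C@@H](C)CC/C=C(/COC(C)=O)C[C@H](OC(=O)CO[Si](C)(C)C(C)(C)C)[C@@H]12 | intermediate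
22 | [(3aS,4S,6E,10S,11aS)-4-(hydroxyacetoxy)-10-methyl-3-methylidene-2-oxo-2,3,3a,4,5,8,9,10,11,11a-decahydrocyclodeca[b]furan-6-yl]methyl acetate (CNP0156635.1) | C=C1C(=O)O[C@H]2C[C@@H](C)CC/C=C(/COC(C)=O)C[C@H](OC(=O)CO)[C@@H]12 | target

Total step count: 14. Longest linear sequence: 12 steps (steps 1–6 and 9–14); steps 7–8 form the second branch.

Steps most likely to fail

Step 13 (key step). What may go wrong: intermolecular coupling to dimers and oligomers instead of ring closure, reduction of the C–I bond to C–H, 1,2-shift or loss of the β-acyloxy group at the radical or alkylnickel stage, and insertion of nickel into the allylic acetate. Fallback: the order of acylation and ring closure is reversed and the alkyl electrophile is changed to an epoxide, so that no β-acyloxy radical is involved. The fallback sets out from iodohydrin 18, which is closed with Ag2O in CH2Cl2 to the terminal epoxide F1 with retention at the carbinol carbon. F1 is then submitted to the nickel-catalysed reductive coupling of an alkenyl bromide with an epoxide under iodide co-catalysis (NiBr2·DME, 2,2′-bipyridine, NaI, Et3N·HCl, Mn powder, DMPU, high dilution), in which iodide opens the epoxide at its CH2 terminus and the same C5–C6 bond closes the ring to the macrocyclic secondary alcohol F2. Steglich esterification of F2 with acid 19 (DIC, DMAP) comes back to the route at 21.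

Step 9. What may go wrong: poor or reversed facial selectivity of the aldehyde addition relative to the dioxolane stereocentre, which would give the cis-lactone with both new centres inverted. Fallback: the enantiomeric three-carbon building block is used and the carbinol centre is corrected later by inversion. The fallback sets out from aldehyde 10 and commercially available (R)-glyceraldehyde acetonide F3, which is taken through the same Morita–Baylis–Hillman reaction to the adduct F4 and the same bromination to the enantiomeric allylic bromide F5. Indium Barbier reaction of F5 with 10 would then give, via the hydroxy ester F6, the cis-lactone F7, in which the two lactone centres are as in 16 and only the dioxolane carbon is inverted. Acetonide hydrolysis to the epimeric diol F8, primary iodination to the epimeric iodohydrin F9 and Mitsunobu esterification of F9 with acid 19 (PPh3, DIAD), which inverts the secondary carbinol, come back to the route at 20.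

Step 11. What may go wrong: activation of the secondary hydroxyl as well, leading to loss of both hydroxyls by reductive elimination to the terminal alkene or to mixed iodides, and reversible addition of the phosphine to the methylene lactone. Fallback: phosphorus is avoided and the primary position is differentiated through a tin acetal. The fallback sets out from diol 17, which is sulfonylated selectively at the primary hydroxyl (TsCl, Et3N, Bu2SnO cat., CH2Cl2) to the primary tosylate F10; Finkelstein displacement of F10 (NaI, acetone, 50 °C) comes back to the route at 18.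

Further compounds
F1 | step 13 | (2Z,6S)-2-bromo-6-methyl-7-[(2S,3S)-4-methylidene-3-[(2R)-oxiran-2-yl]-5-oxooxolan-2-yl]hept-2-en-1-yl acetate | C=C1C(=O)O[C@@H](C[C@@H](C)CC/C=C(/COC(C)=O)Br)[C@H]1[C@@H]2CO2
F2 | step 13 | [(3aR,4S,6E,10S,11aS)-4-hydroxy-10-methyl-3-methylidene-2-oxo-2,3,3a,4,5,8,9,10,11,11a-decahydrocyclodeca[b]furan-6-yl]methyl acetate | C=C1C(=O)O[C@H]2C[C@@H](C)CC/C=C(/COC(C)=O)C[C@H](O)[C@@H]12
F3 | step 9 | (R)-2,2-dimethyl-1,3-dioxolane-4-carbaldehyde | O=C[C@H]1COC(C)(C)O1
F4 | step 9 | methyl 2-{[(4R)-2,2-dimethyl-1,3-dioxolan-4-yl](hydroxy)methyl}prop-2-enoate | C=C(C(=O)OC)C(O)[C@H]1COC(C)(C)O1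
F5 | step 9 | methyl (2Z)-2-(bromomethyl)-3-[(4S)-2,2-dimethyl-1,3-dioxolan-4-yl]prop-2-enoate | BrC/C(C(=O)OC)=C\[C@H]1COC(C)(C)O1
F6 | step 9 | methyl (3S,4S,6S,9Z)-11-acetoxy-10-bromo-3-[(4S)-2,2-dimethyl-1,3-dioxolan-4-yl]-4-hydroxy-6-methyl-2-methylideneundec-9-enoate | C=C(C(=O)OC)[C@H]([C@H]1COC(C)(C)O1)[C@@H](O)C[C@@H](C)CC/C=C(/COC(C)=O)Br
F7 | step 9 | (2Z,6S)-2-bromo-7-[(2S,3S)-3-[(4S)-2,2-dimethyl-1,3-dioxolan-4-yl]-4-methylidene-5-oxooxolan-2-yl]-6-methylhept-2-en-1-yl acetate | C=C1C(=O)O[C@@H](C[C@@H](C)CC/C=C(/COC(C)=O)Br)[C@H]1[C@H]2COC(C)(C)O2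
F8 | step 9 | (2Z,6S)-2-bromo-7-[(2S,3R)-3-[(1S)-1,2-dihydroxyethyl]-4-methylidene-5-oxooxolan-2-yl]-6-methylhept-2-en-1-yl acetate | C=C1C(=O)O[C@@H](C[C@@H](C)CC/C=C(/COC(C)=O)Br)[C@H]1[C@@H](CO)O
F9 | step 9 | (2Z,6S)-2-bromo-7-[(2S,3R)-3-[(1S)-1-hydroxy-2-iodoethyl]-4-methylidene-5-oxooxolan-2-yl]-6-methylhept-2-en-1-yl acetate | C=C1C(=O)O[C@@H](C[C@@H](C)CC/C=C(/COC(C)=O)Br)[C@H]1[C@@H](CI)O
F10 | step 11 | (2Z,6S)-2-bromo-7-[(2S,3R)-3-[(1R)-1-hydroxy-2-{[(4-methylphenyl)sulfonyl]oxy}ethyl]-4-methylidene-5-oxooxolan-2-yl]-6-methylhept-2-en-1-yl acetate | C=C1C(=O)O[C@@H](C[C@@H](C)CC/C=C(/COC(C)=O)Br)[C@H]1[C@H](COS(=O)(=O)c2ccc(C)cc2)O
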